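The ratio I started from, when you asked for a quick number, was J lost over D charged. In the spring run at 4.00 h it read 0.954, so there D looked like the limiting reagent, with J charged in excess.

| flask | J | D | remark | time | volume of the second phase over the first |
|---|---|---|---|---|---|
| winter | 0.042 M | 0.0308 M | run made earlier |  |  |
| spring | 0.33 M | 0.0308 M | run made earlier |  |  |
| Friday's | 0.030 M | 0.0308 M |  | 4.0 h | 0.25 |
| Monday's | 0.060 M | 0.0308 M |  | 4.0 h | 0.25 |
| Saturday's | 0.12 M | 0.0308 M |  | 4.0 h | 0.25 |
| Wednesday's | 0.25 M | 0.0308 M |  | 4.0 h | 0.25 |

- winter (time / h: E / %, J / %): 0.250: 7.4, 89.8; 0.833: 11.5, 70.7; 1.33: 9.4, 63.4; 2.00: 7.0, 57.2; 3.00: 4.3, 51.2; 4.00: 4.2, 48.4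
- spring (time / h: E / %, J / %): 0.250: 4.2, 93.8; 0.833: 3.4, 92.0; 1.33: 2.8, 90.4; 2.00: 0.5, 91.1; 3.00: 0.2, 91.3; 4.00: 0.2, 91.1

(standard deviation of a reading: 0.5 percentage points)

- in the second phase: D; everything else is in the first
- charges count per volume of the first phase; a concentration in a rate is the amount of a species over the volume of its own phase; every rate counts per litre of the first phase
- the earlier runs hold the two phases in the same ratio of volumes as the flask asked about
- a reading or a percentage of E counts all its forms, free or not
- the concentration of E that is asked is that of its free form alone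
- "hardly changes" means that all values lie within two and a half points (for a concentration: within two and a half percent of the largest)

- [E] (only what is free in solution, in the first phase) at the end for Friday's, Monday's, Saturday's, Wednesday's, in this order
- the shape of the row from first to last (falls, then rises / rises, then falls / rises all the way / hardly changes / falls all the way)

That ratio made me distrust the percentages. A percent of E is counted against the J charged, so the same E in a litre prints as a smaller percent in a flask with a larger charge. I therefore read E per litre. I carried the end residue, the percent of E at the end of a run multiplied by the J charged, 1.76 mM from the winter run.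

I tested it on the spring run. The residue over that charge gave 0.535%, and the reading was 0.2%: a gap of 0.33 percentage points against a scatter of 0.5 points. So the two runs could share one residue, though spring tests it weakly.

I committed to about 1.76 mM of c_E in each of your flasks, a nearly flat row, and I assumed that all of the reading was free E.

Your forecast differed: 0.0014 M, 3.900 × 10⁻⁴ M, 9.300 × 10⁻⁵ M, 1.900 × 10⁻⁵ M, so falls all the way. Its ground was this: “This suggests decay through a complex”.

The flask gave 0.00132 M, 0.00148 M, 0.00121 M, 0.00120 M, so rises, then falls: Wednesday's c_E stood at 0.909 of Friday's, where the forecast had 0.0136. The row turned at a starting c_J of 0.047 M.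

    X ⇌ D, rate k1*([X] - [D]/K1) per volume of the first phase (partition coefficient = 4.70, kL = 0.180 min⁻¹)
    J + X → E (k = 0.710 M⁻¹ min⁻¹)
    X + E → Q (k = 2.00 M⁻¹ min⁻¹)
    E → Z (k = 0.0170 min⁻¹)
    E ⇌ L (K = 0.520, k = 0.00690 min⁻¹)
    G ⇌ E, rate k6*(cs6 - [E]) while solid is left; crystals form when [E] > cs6 (solubility = 18.0 mM, k = 0.910 min⁻¹)

Divided by Monday's charge, the residue gave 2.94%, and Monday's flask held 2.46% of E at 4.00 h. Divided by Wednesday's charge, it gave 0.706%, and Wednesday's flask held 0.478% of E at 4.00 h.

Readings and results come from a simulation from invented constants.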